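**Strategy.** Everything rests on cutting ring A between the ring methylene C3 and the gem-dimethyl quaternary carbon C4 (drimane numbering), next to ring-fusion carbon C5. Ring B, with C5 and C10 already set, comes from (R)-carvone by two α′-alkylations. In the key step an iron-hydride hydrogen-atom transfer turns the carvone isopropenyl group into the tertiary C4 radical, which closes ring A 6-exo onto a tosylhydrazone carbon (future C3); loss of sulfinate and dinitrogen then leaves a bare CH2. One operation thus forms the quaternary centre and the trans-decalin and erases its own activating group. The precursor is a monocyclic enone with isopropenyl and 3-(tosylhydrazono)propyl arms on adjacent carbons.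

Key step: step 5

Remark: the target is drawn as the free aryl hydrogen sulfate and is taken as such, so the last step ends with a brief proton exchange of the sulfate salt. Drimane numbering is used for the terpenoid part (C11 is the benzylic carbon); α and β faces refer to the usual decalin drawing with the angular methyl β.

**Step 1**
Reactants: 1 (R)-(−)-carvone
Product: 3 (5R)-2,6-dimethyl-5-(prop-1-en-2-yl)cyclohex-2-en-1-one (C6 epimer mixture), via carvone lithium dienolate 2 (not isolated)
Conditions: LDA (lithium diisopropylamide), THF, −78 °C; MeI, −78 → 0 °C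
Reagents that add atoms: iodomethane (CI)
Why: Kinetic deprotonation at the α′-methylene gives the cross-conjugated dienolate, which is C-methylated (enolate alkylation); the C6 epimer ratio does not matter because this centre is enolised again in step 2.

**Step 2**
Reactants: 3 (5R)-2,6-dimethyl-5-(prop-1-en-2-yl)cyclohex-2-en-1-one
Product: 5 (5S,6S)-2,6-dimethyl-5-(prop-1-en-2-yl)-6-(prop-2-yn-1-yl)cyclohex-2-en-1-one, via methylcarvone lithium dienolate 4 (not isolated)
Conditions: LDA, THF, −78 °C; propargyl bromide, DMPU, −78 °C → rt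
Reagents that add atoms: 3-bromoprop-1-yne (C#CCBr)
Why: Enolate alkylation in which the electrophile enters anti to the adjacent isopropenyl group, setting the quaternary centre (future C10) with methyl cis and the three-carbon arm trans to the isopropenyl group.

**Step 3**
Reactants: 5 (5S,6S)-2,6-dimethyl-5-(prop-1-en-2-yl)-6-(prop-2-yn-1-yl)cyclohex-2-en-1-one
Product: 6 3-[(1S,6S)-1,3-dimethyl-2-oxo-6-(prop-1-en-2-yl)cyclohex-3-en-1-yl]propanal
Conditions: CpRu(MeCN)3PF6 (cat.), 5,5′-bis(trifluoromethyl)-2,2′-bipyridine (cat.), NMP/H2O, 25 °C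
Reagents that add atoms: water (O)
Why: Anti-Markovnikov hydration of a terminal alkyne through a ruthenium vinylidene puts the oxygen on the terminal carbon and gives the aldehyde, leaving the isopropenyl and enone alkenes untouched.

**Step 4**
Reactants: 6 3-[(1S,6S)-1,3-dimethyl-2-oxo-6-(prop-1-en-2-yl)cyclohex-3-en-1-yl]propanal
Product: 7 N′-[(1E)-3-[(1S,6S)-1,3-dimethyl-2-oxo-6-(prop-1-en-2-yl)cyclohex-3-en-1-yl]propylidene]-4-methylbenzenesulfonohydrazide
Conditions: TsNHNH2, MeOH, rt
Reagents that add atoms: 4-methylbenzenesulfonohydrazide (Cc1ccc(S(=O)(=O)NN)cc1)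
Why: Hydrazone condensation occurs only at the unhindered aldehyde, since the conjugated ketone next to a quaternary carbon does not condense under these conditions.

**Step 5**
Reactants: 7 N′-[(1E)-3-[(1S,6S)-1,3-dimethyl-2-oxo-6-(prop-1-en-2-yl)cyclohex-3-en-1-yl]propylidene]-4-methylbenzenesulfonohydrazide
Product: 10 (4aS,8aS)-2,5,5,8a-tetramethyl-4a,5,6,7,8,8a-hexahydronaphthalen-1(4H)-one, via cyclised tosylhydrazine 8 (not isolated), via alkyl diazene 9 (not isolated)
Conditions: Fe(acac)3, PhSiH3, EtOH, 60 °C; then Et3N, 60–80 °C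
Reagents that add atoms: none
Why: Fe(acac)3/PhSiH3/EtOH forms an iron hydride that transfers a hydrogen atom to the CH2 terminus of the electron-rich 1,1-disubstituted isopropenyl alkene, giving the tertiary radical at the future gem-dimethyl carbon; this nucleophilic radical adds to the electrophilic tosylhydrazone carbon, the hydrazinyl radical is reduced and protonated to 8, and Et3N then expels p-toluenesulfinate to give diazene 9, which loses N2 and leaves the ring CH2. The closest known reaction type is the iron-hydride HAT reductive alkylation of unactivated alkenes with sulfonylhydrazones (alkene–hydrazone coupling, also intramolecular, followed by base-induced cleavage of the tosylhydrazine). Ring A closes in the 6-exo-trig mode onto the C=N carbon through a chair transition state in which the radical arm and the hydrazone arm are trans-diequatorial on the cyclohexenone, so only the trans-fused decalin can form. No new stereocentre is created, because the new quaternary carbon carries two methyl groups and the transiently aminated carbon ends as CH2; the ring fusion is inherited from C5 (carvone) and C10 (step 2). The step needs HAT to the isopropenyl group and not to the enone, and cyclisation faster than reduction of the radical: the electron-poor conjugated alkene is a poor partner for the iron hydride and lies out of reach of the radical for any feasible ring size, and the 6-exo addition to an activated C=N is fast.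

**Step 6**
Reactants: 10 (4aS,8aS)-2,5,5,8a-tetramethyl-4a,5,6,7,8,8a-hexahydronaphthalen-1(4H)-one
Product: 11 (1S,4aS,8aS)-2,5,5,8a-tetramethyl-4a,5,6,7,8,8a-hexahydro-4H-spiro[naphthalene-1,2′-oxirane] (oxirane O β and CH2 α)
Conditions: Me3S+ I−, n-BuLi, THF, −10 °C → rt
Reagents that add atoms: trimethylsulfonium iodide (C[S+](C)C.[I-])
Why: Corey–Chaykovsky epoxidation, in which the unstabilised sulfonium ylide adds 1,2 to the enone carbonyl from the α face, anti to the axial angular methyl; the configuration of this spiro centre is not carried into the target.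

**Step 7**
Reactants: 11 spiro-epoxide
Product: 12 (1S,4aS,8aS)-2,5,5,8a-tetramethyl-1,4,4a,5,6,7,8,8a-octahydronaphthalene-1-carbaldehyde (drim-7-en-11-al)
Conditions: MgBr2·OEt2, Et2O, 0 °C → rt
Reagents that add atoms: none
Why: Meinwald rearrangement, in which Lewis-acid opening at the allylic spiro carbon and a 1,2-hydride shift give the β,γ-unsaturated aldehyde; the formyl group is expected β (equatorial), and this carbon stops being a stereocentre in step 12.

**Step 8**
Reactants: 12 drim-7-en-11-al
Product: 13 (1S,2S,4aS,8aS)-2,5,5,8a-tetramethyldecahydronaphthalene-1-carbaldehyde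
Conditions: H2 (4 atm), 5% Rh/Al2O3, EtOAc, rt
Reagents that add atoms: none
Why: Heterogeneous hydrogenation should deliver hydrogen to the α face of the trisubstituted alkene, because the β face is screened by the axial angular methyl and the β-formyl group, which sets the C8 methyl β (axial, 2S); Rh on alumina is chosen for its low tendency to move the alkene into conjugation.

**Step 9**
Reactants: 14 benzene-1,2,4-triol
Product: 15 1,2,4-tris(methoxymethoxy)benzene
Conditions: NaH, DMF, 0 °C; MOMCl, 0 °C → rt (argon)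
Reagents that add atoms: chloromethyl methyl ether (COCCl)
Why: O-alkylation of the three phenoxides (Williamson-type MOM protection) gives the ether set needed later for ortho-metalation and for non-acidic removal.

**Step 10**
Reactants: 15 1,2,4-tris(methoxymethoxy)benzene
Product: 16 1-bromo-2,4,5-tris(methoxymethoxy)benzene
Conditions: NBS, MeCN, 0 °C, dark
Reagents that add atoms: N-bromosuccinimide (O=C1CCC(=O)N1Br)
Why: Electrophilic aromatic bromination goes to the position ortho to one and para to another alkoxy group, the most activated site of a 1,2,4-trialkoxybenzene.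

**Step 11**
Reactants: 16 1-bromo-2,4,5-tris(methoxymethoxy)benzene; 13 (1S,2S,4aS,8aS)-2,5,5,8a-tetramethyldecahydronaphthalene-1-carbaldehyde
Product: 18 [(1S,2S,4aS,8aS)-2,5,5,8a-tetramethyldecahydronaphthalen-1-yl][2,4,5-tris(methoxymethoxy)phenyl]methanol (carbinol epimers), via aryllithium 17 (not isolated)
Conditions: 16, n-BuLi, THF, −78 °C; then 13, −78 → −20 °C; H2O
Reagents that add atoms: none
Why: Bromine–lithium exchange at −78 °C is faster than ortho-deprotonation and the aryllithium adds 1,2 to the hindered aldehyde (organolithium addition); the carbinol configuration is of no consequence.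

**Step 12**
Reactants: 18 benzylic alcohol
Product: 19 1-{(E)-[(2S,4aS,8aS)-2,5,5,8a-tetramethyl-3,4,4a,5,6,7,8,8a-octahydronaphthalen-1(2H)-ylidene]methyl}-2,4,5-tris(methoxymethoxy)benzene
Conditions: methyl N-(triethylammoniosulfonyl)carbamate (Burgess reagent), toluene, 50 °C
Reagents that add atoms: none
Why: Dehydration in which the sulfamate of this benzylic alcohol, activated by ortho- and para-alkoxy groups, ionises and loses its only β-hydrogen (E1-like), so both carbinol epimers converge on the alkene with the aryl group syn to the C8 methine and anti to quaternary C10 (E), the geometry that the axial C8 methyl leaves free of allylic strain.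

**Step 13**
Reactants: 19 tris-MOM styrene
Product: 21 2,3,6-tris(methoxymethoxy)-5-{(E)-[(2S,4aS,8aS)-2,5,5,8a-tetramethyl-3,4,4a,5,6,7,8,8a-octahydronaphthalen-1(2H)-ylidene]methyl}benzaldehyde, via ortho-lithiated arene 20 (not isolated)
Conditions: n-BuLi, TMEDA, THF, 0 °C; DMF, 0 °C → rt; H2O
Reagents that add atoms: N,N-dimethylformamide (CN(C)C=O)
Why: Directed ortho-metalation, in which the ring position between two MOM ethers is lithiated cooperatively, in preference to the position beside the bulky alkenyl group, and the aryllithium is formylated by DMF.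

**Step 14**
Reactants: 21 tris-MOM aldehyde
Product: 23 2,3,6-trihydroxy-5-{(E)-[(2S,4aS,8aS)-2,5,5,8a-tetramethyl-3,4,4a,5,6,7,8,8a-octahydronaphthalen-1(2H)-ylidene]methyl}benzaldehyde, via tris(trimethylsilyl) ether 22 (not isolated)
Conditions: TMSOTf, 2,2′-bipyridyl, MeCN, 0 °C → rt; then H2O (argon)
Reagents that add atoms: none
Why: TMSOTf buffered by 2,2′-bipyridyl converts aryl MOM ethers into aryl silyl ethers without free acid and water then frees the phenols (acetal cleavage), which avoids acid-induced cyclisation of the ortho-hydroxystyrene.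

**Step 15**
Reactants: 23 triol
Product: 26 2-formyl-3,4-dihydroxy-6-{(E)-[(2S,4aS,8aS)-2,5,5,8a-tetramethyl-3,4,4a,5,6,7,8,8a-octahydronaphthalen-1(2H)-ylidene]methyl}phenyl hydrogen sulfate, via catechol phenylboronate 24 (not isolated), via sulfated boronate 25 (not isolated)
Conditions: PhB(OH)2, pyridine, 4 Å MS, rt; SO3·pyridine, 50 °C; aq. mannitol work-up; Dowex 50W (H+ form), 0 °C
Reagents that add atoms: sulfur trioxide–pyridine complex ([O-]S(=O)(=O)[n+]1ccccc1)
Why: Phenylboronic acid ties up the catechol as a cyclic boronate, so the only free hydroxyl, the phenol between the formyl and alkenyl groups, is O-sulfated by SO3·pyridine; aqueous mannitol then releases the catechol and the acid resin gives the hydrogen sulfate.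

**Compound list**

1 | (R)-(−)-carvone, (5R)-2-methyl-5-(prop-1-en-2-yl)cyclohex-2-en-1-one | CC1=CC[C@@H](C(C)=C)CC1=O | starting material
2 | lithium (3R)-6-methyl-3-(prop-1-en-2-yl)cyclohexa-1,5-dien-1-olate (kinetic dienolate of 1) | CC1=CC[C@@H](C(C)=C)C=C1O[Li] | intermediate
3 | (5R)-2,6-dimethyl-5-(prop-1-en-2-yl)cyclohex-2-en-1-one (C6 epimer mixture, trans expected major) | CC1=CC[C@@H](C(C)=C)C(C)C1=O | intermediate
4 | lithium dienolate of 3 (O–Li on C1, C1=C6 and C2=C3 double bonds, C5 unchanged) | CC1=CC[C@@H](C(C)=C)C(C)=C1O[Li] | intermediate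
5 | (5S,6S)-2,6-dimethyl-5-(prop-1-en-2-yl)-6-(prop-2-yn-1-yl)cyclohex-2-en-1-one | CC1=CC[C@@H](C(C)=C)[C@](C)(CC#C)C1=O | intermediate
6 | 3-[(1S,6S)-1,3-dimethyl-2-oxo-6-(prop-1-en-2-yl)cyclohex-3-en-1-yl]propanal | CC1=CC[C@@H](C(C)=C)[C@](C)(CCC=O)C1=O | intermediate
7 | N′-[(1E)-3-[(1S,6S)-1,3-dimethyl-2-oxo-6-(prop-1-en-2-yl)cyclohex-3-en-1-yl]propylidene]-4-methylbenzenesulfonohydrazide | CC1=CC[C@@H](C(C)=C)[C@](C)(CC/C=N/NS(=O)(=O)c2ccc(C)cc2)C1=O | intermediate
8 | N′-[(4aS,8aS)-1,1,4a,6-tetramethyl-5-oxo-1,2,3,4,4a,5,8,8a-octahydronaphthalen-2-yl]-4-methylbenzenesulfonohydrazide (C2 epimers) | CC1=CC[C@H]2C(C)(C)C(NNS(=O)(=O)c3ccc(C)cc3)CC[C@]2(C)C1=O | intermediate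
9 | (4aS,8aS)-6-diazenyl-2,5,5,8a-tetramethyl-4a,5,6,7,8,8a-hexahydronaphthalen-1(4H)-one (C6 epimers) | CC1=CC[C@H]2C(C)(C)C(N=N)CC[C@]2(C)C1=O | intermediate
10 | (4aS,8aS)-2,5,5,8a-tetramethyl-4a,5,6,7,8,8a-hexahydronaphthalen-1(4H)-one | CC1=CC[C@H]2C(C)(C)CCC[C@]2(C)C1=O | intermediate
11 | (1S,4aS,8aS)-2,5,5,8a-tetramethyl-4a,5,6,7,8,8a-hexahydro-4H-spiro[naphthalene-1,2′-oxirane] (O β, CH2 α) | CC1=CC[C@H]2C(C)(C)CCC[C@]2(C)[C@]13CO3 | intermediate
12 | (1S,4aS,8aS)-2,5,5,8a-tetramethyl-1,4,4a,5,6,7,8,8a-octahydronaphthalene-1-carbaldehyde | CC1=CC[C@H]2C(C)(C)CCC[C@]2(C)[C@H]1C=O | intermediate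
13 | (1S,2S,4aS,8aS)-2,5,5,8a-tetramethyldecahydronaphthalene-1-carbaldehyde | C[C@H]1CC[C@H]2C(C)(C)CCC[C@]2(C)[C@H]1C=O | intermediate
14 | benzene-1,2,4-triol | Oc1ccc(O)c(O)c1 | starting material
15 | 1,2,4-tris(methoxymethoxy)benzene | COCOc1ccc(OCOC)c(OCOC)c1 | intermediate
16 | 1-bromo-2,4,5-tris(methoxymethoxy)benzene | COCOc1cc(OCOC)c(OCOC)cc1Br | intermediate
17 | [2,4,5-tris(methoxymethoxy)phenyl]lithium | [Li]c1cc(OCOC)c(OCOC)cc1OCOC | intermediate
18 | [(1S,2S,4aS,8aS)-2,5,5,8a-tetramethyldecahydronaphthalen-1-yl][2,4,5-tris(methoxymethoxy)phenyl]methanol (carbinol epimers) | C[C@H]1CC[C@H]2C(C)(C)CCC[C@]2(C)[C@H]1C(O)c1cc(OCOC)c(OCOC)cc1OCOC | intermediate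
19 | 1-{(E)-[(2S,4aS,8aS)-2,5,5,8a-tetramethyl-3,4,4a,5,6,7,8,8a-octahydronaphthalen-1(2H)-ylidene]methyl}-2,4,5-tris(methoxymethoxy)benzene | C[C@H]1CC[C@H]2C(C)(C)CCC[C@]2(C)/C1=C/c1cc(OCOC)c(OCOC)cc1OCOC | intermediate
20 | 3-lithio derivative of 19 (lithium between the two MOM ethers) | C[C@H]1CC[C@H]2C(C)(C)CCC[C@]2(C)/C1=C/c1cc(OCOC)c(OCOC)c([Li])c1OCOC | intermediate
21 | 2,3,6-tris(methoxymethoxy)-5-{(E)-[(2S,4aS,8aS)-2,5,5,8a-tetramethyl-3,4,4a,5,6,7,8,8a-octahydronaphthalen-1(2H)-ylidene]methyl}benzaldehyde | C[C@H]1CC[C@H]2C(C)(C)CCC[C@]2(C)/C1=C/c1cc(OCOC)c(OCOC)c(C=O)c1OCOC | intermediate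
22 | tris(trimethylsilyl) ether of 23 | C[C@H]1CC[C@H]2C(C)(C)CCC[C@]2(C)/C1=C/c1cc(O[Si](C)(C)C)c(O[Si](C)(C)C)c(C=O)c1O[Si](C)(C)C | intermediate
23 | 2,3,6-trihydroxy-5-{(E)-[(2S,4aS,8aS)-2,5,5,8a-tetramethyl-3,4,4a,5,6,7,8,8a-octahydronaphthalen-1(2H)-ylidene]methyl}benzaldehyde | C[C@H]1CC[C@H]2C(C)(C)CCC[C@]2(C)/C1=C/c1cc(O)c(O)c(C=O)c1O | intermediate
24 | cyclic phenylboronate of the catechol of 23 | C[C@H]1CC[C@H]2C(C)(C)CCC[C@]2(C)/C1=C/c1cc3OB(c4ccccc4)Oc3c(C=O)c1O | intermediate
25 | hydrogen sulfate of 24 at the remaining phenol | C[C@H]1CC[C@H]2C(C)(C)CCC[C@]2(C)/C1=C/c1cc3OB(c4ccccc4)Oc3c(C=O)c1OS(=O)(=O)O | intermediate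
26 | 2-formyl-3,4-dihydroxy-6-{(E)-[(2S,4aS,8aS)-2,5,5,8a-tetramethyl-3,4,4a,5,6,7,8,8a-octahydronaphthalen-1(2H)-ylidene]methyl}phenyl hydrogen sulfate | C[C@H]1CC[C@H]2C(C)(C)CCC[C@]2(C)/C1=C/c1cc(O)c(O)c(C=O)c1OS(=O)(=O)O | target

**Step count.** Total: 15 steps. Longest linear sequence: 13 steps (steps 1–8 and 11–15); steps 9–10 make the arene fragment.

**Steps most likely to fail**

Step 5. The tertiary radical may be reduced before it cyclises (plain hydrogenation of the isopropenyl group), or the cyclised tosylhydrazine may not fragment cleanly. The fallback closes the same bond by a Giese-type 6-endo cyclisation on an acrylate and removes the ester afterwards. It sets out from 3: LDA, THF, −78 °C, then methyl 2-(bromomethyl)acrylate should give methyl 2-{[(1S,6S)-1,3-dimethyl-2-oxo-6-(prop-1-en-2-yl)cyclohex-3-en-1-yl]methyl}prop-2-enoate F1, again by alkylation anti to the isopropenyl group. Fe(acac)3, PhSiH3, EtOH/ethylene glycol, 60 °C should add the same tertiary radical to the acrylate CH2 terminus and give methyl (4aS,8aS)-4,4,7,8a-tetramethyl-8-oxo-1,2,3,4,4a,5,8,8a-octahydronaphthalene-2-carboxylate F2. LiOH, THF/H2O gives (4aS,8aS)-4,4,7,8a-tetramethyl-8-oxo-1,2,3,4,4a,5,8,8a-octahydronaphthalene-2-carboxylic acid F3. Barton decarboxylation (oxalyl chloride, then sodium 2-sulfanylpyridine N-oxide, t-BuSH, hν) comes back to the route at 10.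

Step 8. Hydrogen may be delivered without clear facial preference, or the alkene may migrate into conjugation with the aldehyde on the catalyst. The fallback reduces the alkene at the alcohol oxidation level, where no conjugation is possible. It sets out from 12: NaBH4, MeOH, 0 °C gives [(1S,4aS,8aS)-2,5,5,8a-tetramethyl-1,4,4a,5,6,7,8,8a-octahydronaphthalen-1-yl]methanol F4. H2, PtO2, EtOAc should add hydrogen from the α face, since both the angular methyl and the CH2OH arm sit on the β face, to give [(1S,2S,4aS,8aS)-2,5,5,8a-tetramethyldecahydronaphthalen-1-yl]methanol F5. Dess–Martin periodinane, CH2Cl2 comes back to the route at 13.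

Step 15. The transient boronate may scramble, or the hindered phenol, hydrogen-bonded to the formyl group, may resist sulfation under conditions the boronate tolerates. The fallback masks the catechol covalently so that forcing sulfation can be used. It sets out from 23: 1,1′-carbonyldiimidazole, THF, rt should give the cyclic carbonate 5-hydroxy-2-oxo-6-{(E)-[(2S,4aS,8aS)-2,5,5,8a-tetramethyl-3,4,4a,5,6,7,8,8a-octahydronaphthalen-1(2H)-ylidene]methyl}-1,3-benzodioxole-4-carbaldehyde F6. Excess SO3·pyridine, DMF, 60 °C gives 4-formyl-2-oxo-6-{(E)-[(2S,4aS,8aS)-2,5,5,8a-tetramethyl-3,4,4a,5,6,7,8,8a-octahydronaphthalen-1(2H)-ylidene]methyl}-1,3-benzodioxol-5-yl hydrogen sulfate F7. Aqueous NaHCO3/MeOH opens the carbonate and proton exchange on the acid resin comes back to the route at 26.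

**Further compounds**

F1 | step 5 | methyl 2-{[(1S,6S)-1,3-dimethyl-2-oxo-6-(prop-1-en-2-yl)cyclohex-3-en-1-yl]methyl}prop-2-enoate | CC1=CC[C@@H](C(C)=C)[C@](C)(CC(=C)C(=O)OC)C1=O
F2 | step 5 | methyl (4aS,8aS)-4,4,7,8a-tetramethyl-8-oxo-1,2,3,4,4a,5,8,8a-octahydronaphthalene-2-carboxylate (C2 epimers) | CC1=CC[C@H]2C(C)(C)CC(C(=O)OC)C[C@]2(C)C1=O
F3 | step 5 | (4aS,8aS)-4,4,7,8a-tetramethyl-8-oxo-1,2,3,4,4a,5,8,8a-octahydronaphthalene-2-carboxylic acid (C2 epimers) | CC1=CC[C@H]2C(C)(C)CC(C(=O)O)C[C@]2(C)C1=O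
F4 | step 8 | [(1S,4aS,8aS)-2,5,5,8a-tetramethyl-1,4,4a,5,6,7,8,8a-octahydronaphthalen-1-yl]methanol | CC1=CC[C@H]2C(C)(C)CCC[C@]2(C)[C@H]1CO
F5 | step 8 | [(1S,2S,4aS,8aS)-2,5,5,8a-tetramethyldecahydronaphthalen-1-yl]methanol | C[C@H]1CC[C@H]2C(C)(C)CCC[C@]2(C)[C@H]1CO
F6 | step 15 | 5-hydroxy-2-oxo-6-{(E)-[(2S,4aS,8aS)-2,5,5,8a-tetramethyl-3,4,4a,5,6,7,8,8a-octahydronaphthalen-1(2H)-ylidene]methyl}-1,3-benzodioxole-4-carbaldehyde | C[C@H]1CC[C@H]2C(C)(C)CCC[C@]2(C)/C1=C/c1cc3OC(=O)Oc3c(C=O)c1O
F7 | step 15 | 4-formyl-2-oxo-6-{(E)-[(2S,4aS,8aS)-2,5,5,8a-tetramethyl-3,4,4a,5,6,7,8,8a-octahydronaphthalen-1(2H)-ylidene]methyl}-1,3-benzodioxol-5-yl hydrogen sulfate | C[C@H]1CC[C@H]2C(C)(C)CCC[C@]2(C)/C1=C/c1cc3OC(=O)Oc3c(C=O)c1OS(=O)(=O)O
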